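**Retrosynthetic overview**

1. Enabling feature: in rings A/B/D the sp3 carbon C5 is the middle atom of the skipped diene C15=C4–C5–C1=C10 and carries the oxygen-bearing C6, which is 1,4 to the C3 ketone. This is the retron of a γ-selective pentadienyl-metal addition to C6=O. Ring B is therefore cut at C5–C6, a bond between two acceptor carbons (enone β-carbon C5, carbonyl carbon C6), and closed by polarity reversal (allylic bromide to allylindium) in an intramolecular Barbier reaction on a precursor that already holds ring C as a γ-hydroxylactone.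
2. Ring D with both quaternary centres (C2, C4′) comes from an endo Diels–Alder reaction of dehydrozaluzanin C (rings E, F, G, from dehydrocostus lactone) with a 2-silyloxy diene built on ring A.
3. The diene comes from a Stille union of a bromo-diosphenol ring A block (from cyclopentane-1,2-dione) with a 2-stannyl-1-alkene carrying ring C as a menthyl-acetal lactone; C7 is set by auxiliary-controlled conjugate addition.
4. Ring order: E, F, G (chiral pool), A and C (building blocks), then D (step 13), then B (step 16, last). Only an acetate elimination and a desilylation follow.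

Key step: step 16

Remark: guaiane numbering is used; unprimed atoms are the upper unit (ring A = cyclopentanone C1–C5, ring B = seven-membered ring C1/C5–C10, ring C = its lactone), primed atoms the lower unit (rings E, F, G), and ring D is the cyclohexene C2–C1–C10–C14–C15′–C4′. Compounds 1, 4, 11, 12 and 14 are taken as commercial, and the C3′ carbinol of 2 (drawn as one epimer) and the lactol carbon of 24 are stereochemically inconsequential.

**Route**

Step 1
Reactants: 1 (−)-dehydrocostus lactone
Product: 2 3-epizaluzanin C (3α-hydroxydehydrocostus lactone)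
Conditions: SeO2 (cat.), t-BuOOH, CH2Cl2, 0 °C → rt
Reagents that add atoms: tert-butyl hydroperoxide, CC(C)(C)OO (oxygen delivered through catalytic selenium dioxide, O=[Se]=O)
Why: Allylic oxidation (ene reaction then [2,3]-sigmatropic shift) should attack the activated cyclopentane methylene C3′ next to the C4′=C15′ alkene; the carbinol configuration is erased in step 2.

Step 2
Reactants: 2 3-epizaluzanin C
Product: 3 dehydrozaluzanin C
Conditions: Dess–Martin periodinane, CH2Cl2, 0 °C → rt
Reagents that add atoms: none
Why: Dess–Martin oxidation of the secondary allylic alcohol should give the exo-methylene ketone under non-basic conditions that leave the α-methylene lactone and all four stereocentres untouched.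

Step 3
Reactants: 4 cyclopentane-1,2-dione
Product: 5 3-bromo-2-hydroxycyclopent-2-en-1-one
Conditions: NBS, CH2Cl2, 0 °C
Reagents that add atoms: N-bromosuccinimide, O=C1CCC(=O)N1Br
Why: Electrophilic bromination of the enol (diosphenol) tautomer at its nucleophilic carbon followed by re-enolization should give the bromo-diosphenol.

Step 4
Reactants: 5 3-bromo-2-hydroxycyclopent-2-en-1-one
Product: 6 3-bromo-2-(tert-butyldimethylsilyloxy)cyclopent-2-en-1-one
Conditions: TBSCl, imidazole, DMF, 0 °C → rt
Reagents that add atoms: tert-butyldimethylsilyl chloride, CC(C)(C)[Si](C)(C)Cl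
Why: O-silylation of the acidic enol hydroxyl installs the group that later becomes the C2 silyl ether and directs the key step.

Step 5
Reactants: 6 3-bromo-2-(tert-butyldimethylsilyloxy)cyclopent-2-en-1-one
Product: 8 3-bromo-2-(tert-butyldimethylsilyloxy)-5-[(dimethylamino)methyl]cyclopent-2-en-1-one (racemic), via lithium enolate 7 (not isolated)
Conditions: LiN(i-Pr)2, THF, −78 °C; then CH2=NMe2+ I−, −78 → 0 °C
Reagents that add atoms: N,N-dimethylmethyleneiminium iodide (Eschenmoser's salt), C=[N+](C)C.[I-]
Why: Kinetic α′-deprotonation at the only sp3 α-carbon and Mannich reaction of the enolate with the iminium salt should place the future C15 on C4; the new stereocentre is removed in step 6.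

Step 6
Reactants: 8 Mannich base
Product: 10 3-bromo-2-(tert-butyldimethylsilyloxy)-5-methylidenecyclopent-2-en-1-one, via methiodide 9 (not isolated)
Conditions: MeI, Et2O, rt; then NaHCO3 (aq), CH2Cl2, rt
Reagents that add atoms: none
Why: Quaternization and E1cB elimination of trimethylamine should give the exo-methylene ketone, which cannot move into the ring because that isomer would be a cyclopentadienone.

Step 7
Reactants: 11 5-hydroxyfuran-2(5H)-one (racemic); 12 (+)-menthol
Product: 13 (5S)-5-[(1S,2R,5S)-menthyloxy]furan-2(5H)-one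
Conditions: camphorsulfonic acid (cat.), toluene, reflux (−H2O); crystallization from petroleum ether with acid-mediated epimerization of the mother liquor
Reagents that add atoms: none
Why: Acid-catalysed acetalization followed by crystallization-driven epimerization of the acetal carbon should funnel the material into the single crystalline (5S) diastereomer, the mirror image of the familiar (−)-menthyl series.

Step 8
Reactants: 13 (5S)-menthyloxyfuranone; 14 (4-bromobut-1-yn-1-yl)trimethylsilane
Product: 17 (3R,4S,5S)-3-(hydroxymethyl)-5-[(1S,2R,5S)-menthyloxy]-4-[4-(trimethylsilyl)but-3-yn-1-yl]oxolan-2-one, via Grignard reagent 15 (not isolated), via magnesium enolate 16 (not isolated)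
Conditions: 14, Mg, THF; then 13, CuBr·SMe2 (cat.), THF, −78 °C; then CH2O (gas), −78 → −40 °C; aqueous work-up
Reagents that add atoms: formaldehyde, C=O
Why: Copper-catalysed conjugate addition of the Grignard reagent anti to the menthyloxy group should set C7 as (S), and the aldol reaction of the resulting enolate with formaldehyde trans to the new side chain should set C11.

Step 9
Reactants: 17 silylalkyne
Product: 18 (3R,4S,5S)-4-(but-3-yn-1-yl)-3-(hydroxymethyl)-5-[(1S,2R,5S)-menthyloxy]oxolan-2-one
Conditions: n-Bu4NF, AcOH, THF, 0 °C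
Reagents that add atoms: none
Why: Buffered fluoride should cleave the alkynyl C–Si bond (protodesilylation) without epimerizing or opening the lactone acetal.

Step 10
Reactants: 18 terminal alkyne
Product: 19 [(3R,4S,5S)-4-(but-3-yn-1-yl)-5-[(1S,2R,5S)-menthyloxy]-2-oxooxolan-3-yl]methyl acetate
Conditions: Ac2O, pyridine, CH2Cl2, 0 °C
Reagents that add atoms: acetic anhydride, CC(=O)OC(C)=O
Why: Acylation of the primary alcohol gives a β-acetoxy lactone that is a latent α-methylene lactone and cannot form an internal acetal with C6 later.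

Step 11
Reactants: 19 alkyne acetate
Product: 20 [(3R,4S,5S)-5-[(1S,2R,5S)-menthyloxy]-2-oxo-4-[3-(trimethylstannyl)but-3-en-1-yl]oxolan-3-yl]methyl acetate
Conditions: Me3SnSnMe3, MeLi, THF, −20 °C; CuBr·SMe2, −78 °C; then 19, MeOH, −63 °C
Reagents that add atoms: hexamethylditin, C[Sn](C)(C)[Sn](C)(C)C (delivered as (trimethylstannyl)copper–dimethyl sulfide, C[Sn](C)(C)[Cu].CSC)
Why: Syn-stannylcupration of the terminal alkyne with kinetic protonation by methanol at low temperature should place tin on the internal carbon and give the 2-stannyl-1-alkene, with the ester groups tolerated.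

Step 12
Reactants: 20 alkenylstannane; 10 bromo dienone
Product: 21 diene: 2-(tert-butyldimethylsilyloxy)-5-methylidenecyclopent-2-en-1-one bearing at C3 a buta-1-en-2-yl chain that ends in the (6S,7S,11R) lactone acetal
Conditions: Pd2(dba)3 (cat.), AsPh3, CuI (cat.), DMF, rt → 40 °C
Reagents that add atoms: none
Why: Stille coupling of the β-bromo enone with the alkenylstannane, with copper co-catalysis for the hindered 1,1-disubstituted stannane, should form the C1–C10 bond under neutral conditions and deliver the 1-silyloxy diene C2=C1–C10=C14.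

Step 13
Reactants: 21 diene; 3 dehydrozaluzanin C
Product: 22 Diels–Alder adduct: rings A, D, E, F, G and the lactone acetal ring C in place; C2 silyloxy cis to C5′ on ring D; C2–C4′ bond on the H1′/H5′ face of ring E
Conditions: 3 (3 equiv), BHT (cat.), toluene, 60 °C, dark
Reagents that add atoms: none
Why: Diels–Alder reaction in which the unsubstituted diene terminus C14 bonds to the β-carbon C15′ of the exo-methylene ketone (ortho/para regiochemistry), the diene adds to the convex face of 3 (syn to H1′ and H5′) to set C4′, and the ketone-endo transition state (C3′=O under the diene, bulky C5′ branch outside) sets C2 with its oxygen cis to C5′; excess 3 suppresses self-addition of the diene to its own enone.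

Step 14
Reactants: 22 Diels–Alder adduct
Product: 23 allylic bromide: ring A as 2-(bromomethyl)-4-ylidene-cyclopent-2-enone (C15–Br, C4=C5, C1=C10)
Conditions: NBS (1.05 equiv), AIBN (cat.), PhCF3, 70 °C
Reagents that add atoms: N-bromosuccinimide, O=C1CCC(=O)N1Br
Why: Wohl–Ziegler bromination should abstract the weakest hydrogen (doubly allylic C5–H between C4=C15 and C1=C10) and transfer bromine to the primary terminus C15 to give the fully conjugated dienone; any regioisomeric allylic bromide would converge on the same allylmetal in step 16.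

Step 15
Reactants: 23 allylic bromide menthyl acetal
Product: 24 γ-hydroxylactone (lactol, both C6 epimers) of the allylic bromide
Conditions: CF3CO2H/H2O (4:1), CH2Cl2, 0 °C → rt
Reagents that add atoms: water, O
Why: Acid hydrolysis of the mixed acetal should release the auxiliary and leave ring C as a closed hydroxylactone, while the tertiary silyl ether, the acetate and the allylic bromide survive aqueous acid.

Step 16
Reactants: 24 γ-hydroxylactone allylic bromide
Product: 26 ring-B-closed heptacycle (C2 silyl ether; 11-acetoxymethyl; H5α H6β H7α), via pentadienylindium dibromide 25 (not isolated)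
Conditions: In powder (3 equiv), NaI (cat.), THF/H2O (3:1), 0.005 M, rt; then citric acid (aq)
Reagents that add atoms: none
Why: Indium metal inserts into the allylic C15–Br bond of 24 to give the pentadienylindium 25, which turns C5, the electrophilic β-carbon of the dienone, into a nucleophile (polarity reversal) and lets it attack C6, itself an electrophilic carbon, supplied as the aldehyde tautomer of the hydroxylactone; the γ-oxido acid returns at once to the butyrolactone already present in 24, so ring B is the only ring the step adds. The closest known reaction type is the aqueous Barbier allylation of aldehydes and of lactols (pseudo-acids) with 2-(bromomethyl) enones and acrylates, including its intramolecular form used for seven-membered carbocycles. Ring B closes by C5–C6 bond formation through a six-membered Zimmerman–Traxler transition state (In–C15–C4=C5···C6=O), a 7-exo closure seen from the carbocycle, which makes attack through C5 (γ) obligatory and excludes C15 (nine-membered ring) and C10 (no cyclic array, fully substituted). C5 is controlled by the C2 quaternary centre, whose tertiary silyl ether lies over ring A so that the aldehyde adds to the opposite face; C6 is controlled by the chair transition state, in which the ring-fixed E-type γ-substituent C1 and the aldehyde substituent C7 are both equatorial, giving the anti adduct (H5/H6 trans), and the preset C7 centre then makes the lactone trans-fused. The step needs γ- over ε-regioselectivity, anti diastereoselectivity and chemoselectivity for the aldehyde over two ketones, two lactones and an acetate; the cyclic transition state and the low basicity and aldehyde preference of allylindium reagents in water should secure them. The same event moves the double bond to C4=C15 and so unveils the exo-methylene ketone and the skipped diene C15=C4–C5–C1=C10 of the target.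

Step 17
Reactants: 26 acetoxymethyl lactone
Product: 27 C2-silyl ether of the target
Conditions: DBU, CH2Cl2, 0 °C
Reagents that add atoms: none
Why: E1cB elimination of acetic acid from the β-acetoxy lactone should give the α-methylene lactone, while the silyl ether blocks retro-aldol cleavage of the C2–C4′ bond and the non-enolizable C5–H stays in place.

Step 18
Reactants: 27 silyl ether
Product: 28 CNP0269880.2 (target)
Conditions: HF·pyridine, pyridine/THF, 0 °C → rt
Reagents that add atoms: none
Why: Fluoride-mediated desilylation under mildly acidic conditions should free the tertiary alcohol without the basic conditions that would trigger retro-aldol or α-ketol rearrangement of the β-hydroxy and α-hydroxy ketone array.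

**Compound list**

1 | (−)-dehydrocostus lactone | C=C1CC[C@H]2C(=C)CC[C@H]3C(=C)C(=O)O[C@@H]3[C@H]21 | starting material
2 | 3-epizaluzanin C (3α-hydroxydehydrocostus lactone) | C=C1[C@H](O)C[C@H]2C(=C)CC[C@H]3C(=C)C(=O)O[C@@H]3[C@H]21 | intermediate
3 | dehydrozaluzanin C | C=C1C(=O)C[C@H]2C(=C)CC[C@H]3C(=C)C(=O)O[C@@H]3[C@H]21 | intermediate
4 | cyclopentane-1,2-dione | O=C1CCCC1=O | starting material
5 | 3-bromo-2-hydroxycyclopent-2-en-1-one | O=C1CCC(Br)=C1O | intermediate
6 | 3-bromo-2-(tert-butyldimethylsilyloxy)cyclopent-2-en-1-one | O=C1CCC(Br)=C1O[Si](C)(C)C(C)(C)C | intermediate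
7 | lithium enolate of 6 | [Li]OC1=CCC(Br)=C1O[Si](C)(C)C(C)(C)C | intermediate
8 | 3-bromo-2-(tert-butyldimethylsilyloxy)-5-[(dimethylamino)methyl]cyclopent-2-en-1-one (racemic) | CN(C)CC1CC(Br)=C(O[Si](C)(C)C(C)(C)C)C1=O | intermediate
9 | methiodide of 8 | C[N+](C)(C)CC1CC(Br)=C(O[Si](C)(C)C(C)(C)C)C1=O.[I-] | intermediate
10 | 3-bromo-2-(tert-butyldimethylsilyloxy)-5-methylidenecyclopent-2-en-1-one | C=C1CC(Br)=C(O[Si](C)(C)C(C)(C)C)C1=O | intermediate
11 | 5-hydroxyfuran-2(5H)-one (racemic) | O=C1C=CC(O)O1 | starting material
12 | (+)-menthol, (1S,2R,5S) | CC(C)[C@H]1CC[C@H](C)C[C@@H]1O | starting material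
13 | (5S)-5-[(1S,2R,5S)-menthyloxy]furan-2(5H)-one | O=C1C=C[C@@H](O[C@H]2C[C@@H](C)CC[C@@H]2C(C)C)O1 | intermediate
14 | (4-bromobut-1-yn-1-yl)trimethylsilane | C[Si](C)(C)C#CCCBr | starting material
15 | [4-(trimethylsilyl)but-3-yn-1-yl]magnesium bromide | C[Si](C)(C)C#CCC[Mg]Br | intermediate
16 | bromomagnesium enolate of the conjugate adduct (C7 S, C6 S) | Br[Mg]OC1=C[C@H](CCC#C[Si](C)(C)C)[C@@H](O[C@H]2C[C@@H](C)CC[C@@H]2C(C)C)O1 | intermediate
17 | (3R,4S,5S)-3-(hydroxymethyl)-5-[(1S,2R,5S)-menthyloxy]-4-[4-(trimethylsilyl)but-3-yn-1-yl]oxolan-2-one | C[Si](C)(C)C#CCC[C@H]1[C@H](CO)C(=O)O[C@@H]1O[C@H]2C[C@@H](C)CC[C@@H]2C(C)C | intermediate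
18 | (3R,4S,5S)-4-(but-3-yn-1-yl)-3-(hydroxymethyl)-5-[(1S,2R,5S)-menthyloxy]oxolan-2-one | C#CCC[C@H]1[C@H](CO)C(=O)O[C@@H]1O[C@H]2C[C@@H](C)CC[C@@H]2C(C)C | intermediate
19 | [(3R,4S,5S)-4-(but-3-yn-1-yl)-5-[(1S,2R,5S)-menthyloxy]-2-oxooxolan-3-yl]methyl acetate | C#CCC[C@H]1[C@H](COC(C)=O)C(=O)O[C@@H]1O[C@H]2C[C@@H](C)CC[C@@H]2C(C)C | intermediate
20 | [(3R,4S,5S)-5-[(1S,2R,5S)-menthyloxy]-2-oxo-4-[3-(trimethylstannyl)but-3-en-1-yl]oxolan-3-yl]methyl acetate | C=C([Sn](C)(C)C)CC[C@H]1[C@H](COC(C)=O)C(=O)O[C@@H]1O[C@H]2C[C@@H](C)CC[C@@H]2C(C)C | intermediate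
21 | silyloxy diene (ring A with C4 exo-methylene; C10=C14; side chain with (6S,7S,11R) lactone acetal) | C=C1CC(C(=C)CC[C@H]2[C@H](COC(C)=O)C(=O)O[C@@H]2O[C@H]3C[C@@H](C)CC[C@@H]3C(C)C)=C(O[Si](C)(C)C(C)(C)C)C1=O | intermediate
22 | Diels–Alder adduct (rings A, D, E, F, G; C2 silyloxy cis to C5′; C5 methylene) | C=C1C(=O)[C@]2(O[Si](C)(C)C(C)(C)C)C(C1)=C(CC[C@H]3[C@H](COC(C)=O)C(=O)O[C@@H]3O[C@H]4C[C@@H](C)CC[C@@H]4C(C)C)CC[C@]21C(=O)C[C@H]2C(=C)CC[C@H]3C(=C)C(=O)O[C@@H]3[C@H]21 | intermediate
23 | allylic bromide (C15–Br; C4=C5; C1=C10) menthyl acetal | BrCC1=CC2=C(CC[C@H]6[C@H](COC(C)=O)C(=O)O[C@@H]6O[C@H]7C[C@@H](C)CC[C@@H]7C(C)C)CC[C@]3(C(=O)C[C@H]4C(=C)CC[C@H]5C(=C)C(=O)O[C@@H]5[C@H]43)[C@]2(O[Si](C)(C)C(C)(C)C)C1=O | intermediate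
24 | allylic bromide γ-hydroxylactone (C6 epimers) | BrCC1=CC2=C(CC[C@H]6[C@H](COC(C)=O)C(=O)OC6O)CC[C@]3(C(=O)C[C@H]4C(=C)CC[C@H]5C(=C)C(=O)O[C@@H]5[C@H]43)[C@]2(O[Si](C)(C)C(C)(C)C)C1=O | intermediate
25 | pentadienylindium dibromide derived from 24 | Br[In](Br)CC1=CC2=C(CC[C@H]6[C@H](COC(C)=O)C(=O)OC6O)CC[C@]3(C(=O)C[C@H]4C(=C)CC[C@H]5C(=C)C(=O)O[C@@H]5[C@H]43)[C@]2(O[Si](C)(C)C(C)(C)C)C1=O | intermediate
26 | ring-B-closed heptacycle (C2 silyl ether; 11R acetoxymethyl; 5R, 6S, 7S) | C=C1C(=O)[C@]2(O[Si](C)(C)C(C)(C)C)C3=C(CC[C@H]4[C@H](COC(C)=O)C(=O)O[C@@H]4[C@@H]13)CC[C@]21C(=O)C[C@H]2C(=C)CC[C@H]3C(=C)C(=O)O[C@@H]3[C@H]21 | intermediate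
27 | C2-(tert-butyldimethylsilyl) ether of the target | C=C1C(=O)[C@]2(O[Si](C)(C)C(C)(C)C)C3=C(CC[C@H]4C(=C)C(=O)O[C@@H]4[C@@H]13)CC[C@]21C(=O)C[C@H]2C(=C)CC[C@H]3C(=C)C(=O)O[C@@H]3[C@H]21 | intermediate
28 | CNP0269880.2 | C=C1C(=O)[C@]2(O)C3=C(CC[C@H]4C(=C)C(=O)O[C@@H]4[C@@H]13)CC[C@]21C(=O)C[C@H]2C(=C)CC[C@H]3C(=C)C(=O)O[C@@H]3[C@H]21 | target

**Step count and risks**

Total step count: 18. Longest linear sequence: 12 steps (7 → 8 → 9 → 10 → 11 → 12 → 13 → 14 → 15 → 16 → 17 → 18).

Steps most likely to fail:

Step 13. The cycloaddition may stall because the silyloxy group sits at the inside position of the diene terminus and two adjacent quaternary centres must form, so self-addition of the diene to its own exo-methylene ketone can take over. Fallback, setting out from 20 and returning at 22: put the C2 oxygen in after ring D instead of before. Commercial 3-bromocyclopent-2-en-1-one is α′-methylenated (paraformaldehyde, diisopropylammonium trifluoroacetate, THF, reflux) to 3-bromo-5-methylidenecyclopent-2-en-1-one F1. Stille coupling of F1 with 20 under the conditions of step 12 gives the oxygen-free diene F2, whose acyl-substituted diene terminus carries only hydrogen inside; this is the diene type by which this dimer family is assembled. Cycloaddition with 3 should then give the C2–H adduct F3 with the same endo and facial sense. The uniquely acidic C2–H (tertiary, α to C3=O, allylic) is removed with one equivalent of KN(SiMe3)2 at −78 °C, and the dienolate is oxidized with 2-(phenylsulfonyl)-3-phenyloxaziridine on the face anti to the C3′ carbonyl branch to give the tertiary alcohol F4. Silylation (TBSOTf, 2,6-lutidine) returns to 22.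

Step 14. Hydrogen abstraction may lose its preference for the doubly allylic C5–H, and bromine may add to the electron-rich exocyclic alkenes of the lower unit. Fallback, setting out from 22 and returning at 23: replace bromine-atom chemistry by a Kharasch–Sosnovsky oxidation (tert-butyl perbenzoate, CuBr (cat.), benzene, 70 °C). The tert-butoxyl radical is a more selective abstractor and does not add to alkenes, and the reaction should give the allylic benzoate F5 (drawn as the C5 ester, both epimers; regioisomers are equivalent). Treatment with MgBr2·OEt2 (CH2Cl2, rt) should then convert F5 by ionic allylic substitution into the thermodynamically preferred primary bromide 23.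

Step 16. Protonolysis of the allylindium by the carboxylic acid tautomer and water, or addition from the face of the silyl ether, may outrun the seven-membered ring closure. Fallback, setting out from 23 and returning at 26: change the electrophile from the aldehyde tautomer to a cyclic acylal. Acetolysis of the menthyl acetal (Ac2O, FeCl3 (cat.), CH2Cl2, 0 °C) gives the 6-acetoxy lactone F6. Indium-mediated allylation of this acylal (In powder, InCl3 (cat.), dry THF/DMF, rt), a known reaction of gem-diacyloxy compounds, should displace the acetate at C6 by the same pentadienylindium under anhydrous, acid-free conditions. The lactone ring is never opened, and 26 is formed directly.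

**Further compounds**

F1 | step 13 | 3-bromo-5-methylidenecyclopent-2-en-1-one | C=C1CC(Br)=CC1=O
F2 | step 13 | oxygen-free diene (3-(buta-1-en-2-yl)-5-methylidenecyclopent-2-en-1-one carrying the lactone acetal chain) | C=C1CC(C(=C)CC[C@H]2[C@H](COC(C)=O)C(=O)O[C@@H]2O[C@H]3C[C@@H](C)CC[C@@H]3C(C)C)=CC1=O
F3 | step 13 | C2–H Diels–Alder adduct | C=C1C(=O)[C@@H]2C(C1)=C(CC[C@H]3[C@H](COC(C)=O)C(=O)O[C@@H]3O[C@H]4C[C@@H](C)CC[C@@H]4C(C)C)CC[C@]21C(=O)C[C@H]2C(=C)CC[C@H]3C(=C)C(=O)O[C@@H]3[C@H]21
F4 | step 13 | C2 tertiary alcohol of the adduct | C=C1C(=O)[C@]2(O)C(C1)=C(CC[C@H]3[C@H](COC(C)=O)C(=O)O[C@@H]3O[C@H]4C[C@@H](C)CC[C@@H]4C(C)C)CC[C@]21C(=O)C[C@H]2C(=C)CC[C@H]3C(=C)C(=O)O[C@@H]3[C@H]21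
F5 | step 14 | C5 allylic benzoate of 22 (both C5 epimers) | C=C1C(=O)[C@]2(O[Si](C)(C)C(C)(C)C)C(C1OC(=O)c5ccccc5)=C(CC[C@H]3[C@H](COC(C)=O)C(=O)O[C@@H]3O[C@H]4C[C@@H](C)CC[C@@H]4C(C)C)CC[C@]21C(=O)C[C@H]2C(=C)CC[C@H]3C(=C)C(=O)O[C@@H]3[C@H]21
F6 | step 16 | 6-acetoxy lactone (acylal, C6 epimers) of the allylic bromide | BrCC1=CC2=C(CC[C@H]6[C@H](COC(C)=O)C(=O)OC6OC(C)=O)CC[C@]3(C(=O)C[C@H]4C(=C)CC[C@H]5C(=C)C(=O)O[C@@H]5[C@H]43)[C@]2(O[Si](C)(C)C(C)(C)C)C1=O
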